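**Plan**

- The cyclohexenone ring carries a tertiary C1'–OH and a C4' ketone placed 1,4 across the C2'=C3' double bond. This is the imprint of a ring 1,3-diene (C1'=C2'–C3'=C4') that has taken up O2 at both ends, so the retrosynthesis first reconnects these two oxygens as an O–O bridge and then cuts C1'–O and C4'–O.
- The next cuts are C1'–C5 (dienyl triflate plus C5 dienylstannane), the C8'–O ester bond (ring alcohol plus glutarate half-ester) and C6'–C8' (silyl dienol ether plus formaldehyde).
- Forward, the carbocycle comes intact from 2,6-dimethylcyclohexanone. The order is enone, C8' hydroxymethyl group, dienyl triflate, glutarate ester, side chain by Stille coupling; the 1,2-dioxene ring is then closed by O2 and opened again by base.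
- Stereochemistry: C6' from a catalytic asymmetric hydroxymethylation; glutarate C3 from esterase desymmetrisation of the prochiral dimethyl ester; C1' from the face of O2 addition, anti to the C6' acyloxymethyl arm; 2Z from the commercial enynol and 4E from syn-hydrostannation.

Key step: step 13

Assumption: the (R,R)-enantiomer of the bipyridine diol ligand is taken to steer formaldehyde to the enol face that gives the (S)-hydroxymethyl enone. The sense must be assigned on the first run; if it is opposite, the (S,S)-ligand is used in the same way.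

**Route**

Step 1
Reactants: 1 2,6-dimethylcyclohexanone (commercial cis/trans mixture)
Product: 2 2-chloro-2,6-dimethylcyclohexan-1-one (mixture of stereoisomers)
Conditions: SO2Cl2, CH2Cl2, 0 °C → rt
Reagents that add atoms: sulfuryl chloride, ClS(Cl)(=O)=O
Why: Electrophilic α-chlorination of the ketone through its enol places chlorine on a tertiary α-carbon (α-halogenation of a ketone); the isomer mixture of 1 is acceptable because both stereocentres are erased in steps 2 and 3.

Step 2
Reactants: 2 2-chloro-2,6-dimethylcyclohexan-1-one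
Product: 3 2,6-dimethylcyclohex-2-en-1-one (racemic)
Conditions: Li2CO3, LiBr, DMF, 120 °C
Reagents that add atoms: none
Why: Halide exchange and base-mediated dehydrohalogenation of the α-halo ketone should give the more substituted, endocyclic conjugated enone.

Step 3
Reactants: 3 2,6-dimethylcyclohex-2-en-1-one
Product: 4 [(2,6-dimethylcyclohexa-1,5-dien-1-yl)oxy]trimethylsilane
Conditions: LiN(iPr)2, THF, −78 °C; Me3SiCl, −78 °C → rt
Reagents that add atoms: chlorotrimethylsilane, C[Si](C)(C)Cl
Why: Kinetic deprotonation of an enone by a lithium amide takes the α' proton at C6, and O-silylation of the cross-conjugated dienolate gives the 2-silyloxy-1,3-diene, which flattens C6 (silyl enol ether formation).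

Step 4
Reactants: 4 [(2,6-dimethylcyclohexa-1,5-dien-1-yl)oxy]trimethylsilane; 5 formaldehyde (37% aqueous)
Product: 6 (S)-6-(hydroxymethyl)-2,6-dimethylcyclohex-2-en-1-one
Conditions: aq. CH2O (5 equiv), Sc(OTf)3 (10 mol %), (R,R)-6,6'-bis(1-hydroxy-2,2-dimethylpropyl)-2,2'-bipyridine (12 mol %), DME/H2O 9:1, −20 °C
Reagents that add atoms: formaldehyde (5), C=O
Why: In this catalytic asymmetric Mukaiyama aldol reaction with aqueous formaldehyde only the enol carbon C6 of the cross-conjugated dienol ether is nucleophilic, so the C6–CH2OH bond forms there, and the chiral bipyridine-bound Sc(OTf)3 that activates formaldehyde selects the enol face, which sets the quaternary centre as S.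

Step 5
Reactants: 6 (S)-6-(hydroxymethyl)-2,6-dimethylcyclohex-2-en-1-one
Product: 7 (S)-6-{[(tert-butyldimethylsilyl)oxy]methyl}-2,6-dimethylcyclohex-2-en-1-one
Conditions: TBSCl, imidazole, DMF, 0 °C → rt
Reagents that add atoms: tert-butyldimethylsilyl chloride, CC(C)(C)[Si](C)(C)Cl
Why: Standard silylation of a primary alcohol under mild base avoids retro-aldol loss of formaldehyde and masks the hydroxyl for the enolisation in step 6.

Step 6
Reactants: 7 (S)-6-{[(tert-butyldimethylsilyl)oxy]methyl}-2,6-dimethylcyclohex-2-en-1-one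
Product: 8 (S)-6-{[(tert-butyldimethylsilyl)oxy]methyl}-2,6-dimethylcyclohexa-1,3-dien-1-yl trifluoromethanesulfonate
Conditions: LiN(iPr)2, THF, −78 → −20 °C; PhNTf2, −78 °C → rt; aq. NH4Cl
Reagents that add atoms: N-phenylbis(trifluoromethanesulfonimide), O=S(=O)(N(c1ccccc1)S(=O)(=O)C(F)(F)F)C(F)(F)F
Why: With the α' carbon quaternary the amide base can only remove a γ proton at C4, and O-sulfonylation of the linear dienolate gives the cyclohexa-1,3-dienyl triflate (enol triflate formation) without touching the C6 centre.

Step 7
Reactants: 8 (S)-6-{[(tert-butyldimethylsilyl)oxy]methyl}-2,6-dimethylcyclohexa-1,3-dien-1-yl trifluoromethanesulfonate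
Product: 9 (S)-6-(hydroxymethyl)-2,6-dimethylcyclohexa-1,3-dien-1-yl trifluoromethanesulfonate
Conditions: HF·pyridine, pyridine, THF, 0 °C → rt
Reagents that add atoms: none
Why: Buffered HF cleaves the primary silyl ether through the strong Si–F bond while the enol triflate and the diene are inert to it (fluoride desilylation).

Step 8
Reactants: 10 dimethyl 3-hydroxy-3-methylpentanedioate (dimethyl 3-hydroxy-3-methylglutarate)
Product: 11 (S)-3-hydroxy-5-methoxy-3-methyl-5-oxopentanoic acid (the (S)-monomethyl ester)
Conditions: pig liver esterase, 0.1 M phosphate buffer pH 8, 1 M NaOH (pH-stat), 25 °C; then HCl to pH 2, EtOAc extraction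
Reagents that add atoms: water, O
Why: Esterase hydrolysis of one of the two enantiotopic ester groups of the prochiral diester (enzymatic desymmetrisation) creates the C3 stereocentre, the (S)-half-ester being the enantiomer expected from this enzyme with this substrate.

Step 9
Reactants: 9 (S)-6-(hydroxymethyl)-2,6-dimethylcyclohexa-1,3-dien-1-yl trifluoromethanesulfonate; 11 (S)-3-hydroxy-5-methoxy-3-methyl-5-oxopentanoic acid
Product: 12 [(1S)-1,3-dimethyl-2-(trifluoromethanesulfonyloxy)cyclohexa-2,4-dien-1-yl]methyl methyl (3R)-3-hydroxy-3-methylpentanedioate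
Conditions: EDC·HCl, DMAP (cat.), CH2Cl2, 0 °C → rt
Reagents that add atoms: none
Why: Steglich esterification through the O-acylisourea and acylpyridinium ion acylates the primary neopentyl alcohol, the tertiary hydroxyl of 11 being too hindered to compete, and no bond to either stereocentre is touched (the glutarate descriptor changes from S to R only through the CIP priorities).

Step 10
Reactants: 13 (Z)-3-methylpent-2-en-4-yn-1-ol
Product: 14 (Z)-3-methylpent-2-en-4-ynoic acid
Conditions: CrO3, H2SO4, H2O, acetone, 0 °C
Reagents that add atoms: water, O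
Why: Jones oxidation takes the allylic alcohol through the aldehyde hydrate to the acid under conditions in which the trisubstituted Z double bond and the terminal alkyne should survive.

Step 11
Reactants: 14 (Z)-3-methylpent-2-en-4-ynoic acid
Product: 16 tributylstannyl (2Z,4E)-3-methyl-5-(tributylstannyl)penta-2,4-dienoate, via tributylstannyl ynenoate 15 (not isolated)
Conditions: (Bu3Sn)2O (0.5 equiv), 4 Å molecular sieves, THF, rt; then Pd(PPh3)4 (2 mol %), Bu3SnH (1.1 equiv), 0 °C → rt; filtered and concentrated, used without chromatography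
Reagents that add atoms: bis(tributyltin) oxide, CCCC[Sn](CCCC)(CCCC)O[Sn](CCCC)(CCCC)CCCC; tributyltin hydride, CCCC[SnH](CCCC)CCCC
Why: The stannyl ester removes the acidic proton, and zerovalent palladium then catalyses syn addition of Sn–H across the terminal alkyne with tin on the unhindered terminal carbon, since C3 is fully substituted, which gives the 4E vinylstannane with the 2Z bond unchanged (palladium-catalysed hydrostannation).

Step 12
Reactants: 12 the dienyl triflate glutarate ester; 16 tributylstannyl (2Z,4E)-3-methyl-5-(tributylstannyl)penta-2,4-dienoate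
Product: 18 (2Z,4E)-5-[(6R)-6-({[(3R)-3-hydroxy-5-methoxy-3-methyl-5-oxopentanoyl]oxy}methyl)-2,6-dimethylcyclohexa-1,3-dien-1-yl]-3-methylpenta-2,4-dienoic acid, via its tributylstannyl ester 17 (not isolated)
Conditions: Pd2(dba)3 (5 mol %), AsPh3 (40 mol %), NMP, 50 °C, dark; then aq. KF; then 0.5 M HCl to pH 3, 0 °C
Reagents that add atoms: none
Why: Stille coupling: oxidative addition of zerovalent palladium into the C1'–OTf bond, tin-to-palladium transfer of the dienyl group accelerated by the weakly bound AsPh3 in NMP, and reductive elimination form the C1'–C5 bond with retention of both double-bond geometries, and the tributylstannyl ester is cleaved to the free acid by fluoride and acid at work-up (the ring descriptor changes from S to R only through the CIP priorities).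

Step 13
Reactants: 18 the cyclohexa-1,3-dienyl tetraenoic acid; 19 dioxygen
Product: 20 the 1',4'-endoperoxide (2,3-dioxabicyclo[2.2.2]oct-5-ene; O–O bridge on the face of the C6' methyl, anti to the acyloxymethyl arm; 1'R,4'R,6'S in abscisic acid numbering)
Conditions: O2, tetraphenylporphyrin (1 mol %), CH2Cl2, −40 °C, visible light (λ > 450 nm); concentrated cold and used at once
Reagents that add atoms: dioxygen (19), O=O
Why: Energy transfer from the excited porphyrin makes singlet oxygen, which adds suprafacially in a concerted [4+2] cycloaddition to the s-cis ring diene C1'=C2'–C3'=C4', forming the C1'–O and C4'–O bonds. The closest known reaction is the dye-sensitised photooxygenation of 1-substituted cyclohexa-1,3-dienes to 2,3-dioxabicyclo[2.2.2]oct-5-enes. The one new ring, the six-membered 1,2-dioxene made of C1', C2', C3', C4' and the two oxygens, closes by cycloaddition across the diene termini and so bridges the carbocycle. The two new stereocentres, C1' and C4', are set together by the face of attack, which is controlled by C6': the acyloxymethyl arm, the larger group, should sit pseudoaxial to avoid eclipsing the C1' side chain and so shields its own face, and its ester oxygens repel the incoming oxygen, so the bridge should form on the face of the C6' methyl. The step needs this facial selectivity, [4+2] addition over ene reaction at the C2' methyl, and reaction at the ring diene instead of the chain diene; the locked s-cis geometry and low temperature favour cycloaddition, the chain diene is s-trans and deactivated by the carboxyl group, and long-wavelength sensitisation avoids direct excitation of the polyene.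

Step 14
Reactants: 20 the 1',4'-endoperoxide
Product: 21 (2Z,4E)-5-[(1R,6S)-1-hydroxy-6-({[(3R)-3-hydroxy-5-methoxy-3-methyl-5-oxopentanoyl]oxy}methyl)-2,6-dimethyl-4-oxocyclohex-2-en-1-yl]-3-methylpenta-2,4-dienoic acid (CNP0274837.1)
Conditions: Et3N (3 equiv), CH2Cl2, 0 °C → rt; then cold dilute HCl to pH 3
Reagents that add atoms: none
Why: Kornblum–DeLaMare rearrangement: the amine removes the only bridgehead hydrogen, H4', the O–O bond breaks to give the C4' ketone and the C1' alkoxide, and because the C1'–O bond is not broken the C1' configuration from step 13 is kept while the C4' stereocentre is erased.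

**Compound list**

1 | 2,6-dimethylcyclohexanone | CC1CCCC(C)C1=O | starting material
2 | 2-chloro-2,6-dimethylcyclohexan-1-one | CC1CCCC(C)(Cl)C1=O | intermediate
3 | 2,6-dimethylcyclohex-2-en-1-one | CC1CCC=C(C)C1=O | intermediate
4 | [(2,6-dimethylcyclohexa-1,5-dien-1-yl)oxy]trimethylsilane | CC1=C(O[Si](C)(C)C)C(C)=CCC1 | intermediate
5 | formaldehyde | C=O | starting material
6 | (S)-6-(hydroxymethyl)-2,6-dimethylcyclohex-2-en-1-one | OC[C@]1(C)CCC=C(C)C1=O | intermediate
7 | (S)-6-{[(tert-butyldimethylsilyl)oxy]methyl}-2,6-dimethylcyclohex-2-en-1-one | CC(C)(C)[Si](C)(C)OC[C@]1(C)CCC=C(C)C1=O | intermediate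
8 | (S)-6-{[(tert-butyldimethylsilyl)oxy]methyl}-2,6-dimethylcyclohexa-1,3-dien-1-yl trifluoromethanesulfonate | CC(C)(C)[Si](C)(C)OC[C@]1(C)CC=CC(C)=C1OS(=O)(=O)C(F)(F)F | intermediate
9 | (S)-6-(hydroxymethyl)-2,6-dimethylcyclohexa-1,3-dien-1-yl trifluoromethanesulfonate | OC[C@]1(C)CC=CC(C)=C1OS(=O)(=O)C(F)(F)F | intermediate
10 | dimethyl 3-hydroxy-3-methylpentanedioate | COC(=O)CC(C)(O)CC(=O)OC | starting material
11 | (S)-3-hydroxy-5-methoxy-3-methyl-5-oxopentanoic acid | COC(=O)C[C@@](C)(O)CC(=O)O | intermediate
12 | [(1S)-1,3-dimethyl-2-(trifluoromethanesulfonyloxy)cyclohexa-2,4-dien-1-yl]methyl methyl (3R)-3-hydroxy-3-methylpentanedioate | COC(=O)C[C@@](C)(O)CC(=O)OC[C@]1(C)CC=CC(C)=C1OS(=O)(=O)C(F)(F)F | intermediate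
13 | (Z)-3-methylpent-2-en-4-yn-1-ol | C#C/C(C)=C\CO | starting material
14 | (Z)-3-methylpent-2-en-4-ynoic acid | C#C/C(C)=C\C(=O)O | intermediate
15 | tributylstannyl (Z)-3-methylpent-2-en-4-ynoate | C#C/C(C)=C\C(=O)O[Sn](CCCC)(CCCC)CCCC | intermediate
16 | tributylstannyl (2Z,4E)-3-methyl-5-(tributylstannyl)penta-2,4-dienoate | CCCC[Sn](CCCC)(CCCC)/C=C/C(C)=C\C(=O)O[Sn](CCCC)(CCCC)CCCC | intermediate
17 | tributylstannyl ester of 18 | COC(=O)C[C@@](C)(O)CC(=O)OC[C@]1(C)CC=CC(C)=C1/C=C/C(C)=C\C(=O)O[Sn](CCCC)(CCCC)CCCC | intermediate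
18 | (2Z,4E)-5-[(6R)-6-({[(3R)-3-hydroxy-5-methoxy-3-methyl-5-oxopentanoyl]oxy}methyl)-2,6-dimethylcyclohexa-1,3-dien-1-yl]-3-methylpenta-2,4-dienoic acid | COC(=O)C[C@@](C)(O)CC(=O)OC[C@]1(C)CC=CC(C)=C1/C=C/C(C)=C\C(=O)O | intermediate
19 | dioxygen | O=O | starting material
20 | 1',4'-endoperoxide of 18 (peroxide bridge cis to the C6' methyl) | COC(=O)C[C@@](C)(O)CC(=O)OC[C@]1(C)C[C@H]2OO[C@]1(/C=C/C(C)=C\C(=O)O)C(C)=C2 | intermediate
21 | (2Z,4E)-5-[(1R,6S)-1-hydroxy-6-({[(3R)-3-hydroxy-5-methoxy-3-methyl-5-oxopentanoyl]oxy}methyl)-2,6-dimethyl-4-oxocyclohex-2-en-1-yl]-3-methylpenta-2,4-dienoic acid | COC(=O)C[C@@](C)(O)CC(=O)OC[C@]1(C)CC(=O)C=C(C)[C@]1(O)/C=C/C(C)=C\C(=O)O | target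

**Count and risks**

Total steps: 14. Longest linear sequence: 11 steps (steps 1–7, 9, 12, 13, 14).

Most likely to fail:

Step 13. Singlet oxygen may discriminate poorly between the methyl and acyloxymethyl faces, or be diverted into ene hydroperoxidation at the C2' methyl or oxidation of the chain diene. The fallback builds the C1' carbinol by carbonyl addition instead; it sets out from 7 (using 13 and 11) and comes back at 21.
- Allylic oxidation of 7 at C4 (Rh2(caprolactamate)4, tBuOOH, K2CO3, CH2Cl2) should give the enedione F1.
- The less hindered C4 carbonyl is ketalised (TMSOCH2CH2OTMS, TMSOTf, CH2Cl2, −78 °C) to the monoketal F2, and TBAF buffered with AcOH frees the hydroxy ketal F3.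
- The bromomagnesium acetylide–alkoxide made from 13 with EtMgBr is added to the magnesium alkoxide of F3. Chelation between the C1 carbonyl and the 8'-alkoxide should hold the oxymethyl arm in the ring plane and the methyl axial, so the acetylide should enter anti to the methyl and give the acetylenic triol F4; any C1' epimer is removed here.
- NaAlH2(OCH2CH2OMe)2 (Red-Al, THF, 0 °C) trans-reduces the propargylic alcohol to the (2Z,4E)-dienol F5, and MnO2 oxidises only the allylic primary alcohol to the dienal F6.
- EDC/DMAP acylation of the neopentyl 8'-hydroxyl with 11 gives the glutarate dienal F7, and Pinnick oxidation (NaClO2, NaH2PO4, 2-methylbut-2-ene) gives the ketal acid F8.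
- Dilute HCl in aqueous acetone removes the dioxolane and returns to the route at 21.

Step 12. Oxidative addition and transmetalation at the dienyl triflate, flanked by the C2' methyl and the quaternary C6', may be slow, which would allow protodestannylation or homocoupling of the stannane and erosion of the 2Z geometry on prolonged heating. The fallback uses a boron partner with a protected acid; it sets out from 14 (and 12) and comes back at 18.
- 14 is esterified with 2-(trimethylsilyl)ethanol (EDC, DMAP) to the silylethyl ynenoate F9.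
- Hydroboration with pinacolborane catalysed by Cp2ZrHCl (Et3N, CH2Cl2) gives the (2Z,4E)-dienyl boronate F10.
- Suzuki–Miyaura coupling with 12 (PdCl2(dppf), K3PO4, THF/H2O, rt) gives the silylethyl tetraenoate F11.
- TBAF (THF, 0 °C) releases the acid and returns to the route at 18.

Step 4. Enantioface selection may be insufficient or opposite, or the silyl dienol ether may hydrolyse back to the enone before the C–C bond forms. The fallback replaces asymmetric catalysis by resolution; it sets out from 4 and comes back at 6.
- 4 is hydroxymethylated without a chiral ligand (aq. CH2O, Yb(OTf)3, THF/H2O) to the racemic alcohol F12.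
- Esterification with (S)-2-methoxy-2-phenylacetic acid (EDC, DMAP) gives two diastereomeric esters that are separated by chromatography, and the (S)-C6 mandelate F13 is kept.
- Brief methanolysis (K2CO3, MeOH, 0 °C, kept cold to avoid retro-aldol loss of formaldehyde) returns to the route at 6.

**Further compounds**

F1 | step 13 | (S)-6-{[(tert-butyldimethylsilyl)oxy]methyl}-2,6-dimethylcyclohex-2-ene-1,4-dione | CC(C)(C)[Si](C)(C)OC[C@]1(C)CC(=O)C=C(C)C1=O
F2 | step 13 | C4 ethylene ketal of F1 | CC(C)(C)[Si](C)(C)OC[C@]1(C)CC2(OCCO2)C=C(C)C1=O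
F3 | step 13 | (S)-hydroxymethyl enone C4 ethylene ketal | OC[C@]1(C)CC2(OCCO2)C=C(C)C1=O
F4 | step 13 | acetylenic triol (C1' hydroxyl cis to the C6' methyl, 2Z enynol side chain) | OC[C@]1(C)CC2(OCCO2)C=C(C)[C@]1(O)C#C/C(C)=C\CO
F5 | step 13 | (2Z,4E)-dienol triol ketal | OC[C@]1(C)CC2(OCCO2)C=C(C)[C@]1(O)/C=C/C(C)=C\CO
F6 | step 13 | (2Z,4E)-dienal diol ketal | OC[C@]1(C)CC2(OCCO2)C=C(C)[C@]1(O)/C=C/C(C)=C\C=O
F7 | step 13 | 8'-O-glutarate of the dienal ketal | COC(=O)C[C@@](C)(O)CC(=O)OC[C@]1(C)CC2(OCCO2)C=C(C)[C@]1(O)/C=C/C(C)=C\C=O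
F8 | step 13 | C4' ethylene ketal of 21 | COC(=O)C[C@@](C)(O)CC(=O)OC[C@]1(C)CC2(OCCO2)C=C(C)[C@]1(O)/C=C/C(C)=C\C(=O)O
F9 | step 12 | 2-(trimethylsilyl)ethyl (Z)-3-methylpent-2-en-4-ynoate | C#C/C(C)=C\C(=O)OCC[Si](C)(C)C
F10 | step 12 | 2-(trimethylsilyl)ethyl (2Z,4E)-3-methyl-5-(4,4,5,5-tetramethyl-1,3,2-dioxaborolan-2-yl)penta-2,4-dienoate | CC1(C)OB(/C=C/C(C)=C\C(=O)OCC[Si](C)(C)C)OC1(C)C
F11 | step 12 | 2-(trimethylsilyl)ethyl ester of 18 | COC(=O)C[C@@](C)(O)CC(=O)OC[C@]1(C)CC=CC(C)=C1/C=C/C(C)=C\C(=O)OCC[Si](C)(C)C
F12 | step 4 | racemic 6-(hydroxymethyl)-2,6-dimethylcyclohex-2-en-1-one | OCC1(C)CCC=C(C)C1=O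
F13 | step 4 | [(1S)-1,3-dimethyl-2-oxocyclohex-3-en-1-yl]methyl (S)-2-methoxy-2-phenylacetate | CO[C@H](C(=O)OC[C@]1(C)CCC=C(C)C1=O)c1ccccc1
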